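Saturday's flask began at 75 °C and was turned down to 25 °C at 15 h, and I had to say what that turn could still change.

common to all: starting material 0.010 M; gas 1.4 mM (held)

| charge | second substrate | temperature | remark | time |
|---|---|---|---|---|
| ash | 5 mM | 38 °C | run made earlier |  |
| alder | 20 mM | 65 °C | run made earlier |  |
| Tuesday's | 10.0 mM | 50 °C |  | 3.0 d |
| Sunday's | 10.0 mM | 25 °C |  | 3.0 d |
| Wednesday's | 10.0 mM | 75 °C |  | 3.0 d |
| Saturday's | 10.0 mM |  | at 75 °C until 15 h, from then on at 25 °C | 3.0 d |

ash run (percent of the starting material charged)

| time / d | target / % | cross product / % | starting material / % |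
|---|---|---|---|
| 0.833 | 17.9 | 21.3 | 61.4 |
| 2.08 | 17.2 | 20.9 | 61.2 |
| 3.00 | 17.9 | 20.7 | 60.8 |
| 4.00 | 17.5 | 20.6 | 61.4 |
| 5.00 | 17.2 | 21.2 | 61.0 |

alder run (percent of the starting material charged)

| time / h | target / % | cross product / % | starting material / % |
|---|---|---|---|
| 2.50 | 0 | 99.8 | 0.3 |
| 8.00 | 0 | 99.7 | 0.7 |
| 12.0 | 0.6 | 99.8 | 0.4 |
| 20.0 | 0.3 | 99.4 | 0.5 |
| 30.0 | 0.2 | 99.4 | 0.3 |

(readings scatter by 0.3 percentage points)

- at the start none of the gas is in solution

1. the flask with the highest share of target in all that became target or cross product ("all alike" if they lie within 1.5 percentage points) (Tuesday's / Sunday's / Wednesday's / Saturday's / all alike)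
2. share of target in all that became target or cross product, Tuesday's
3. share of target in all that became target or cross product, Sunday's
4. share of target in all that became target or cross product, Wednesday's
5. share of target in all that became target or cross product, Saturday's

I built the flask up one step at a time. With the main step alone, starting material taking up gas to give target, the share asked for is 100 per cent, there being no cross product to share with. The ash run gave that pair a ratio of target to starting material of 0.294.

The second step is starting material joining second substrate to give cross product. Ash stood still, with cross product at 21.3 % after 0.833 d and 21.2 % after 5.00 d, while 61.0 % of starting material stayed unused, so I took second substrate for the limiting reagent. One to one, its charge allowed 50.0 % of the starting material, which would have pulled the share far down.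

But the third step shows in the readings: cross product reached less than that, while the three readings still summed to 99.4 %, so some unseen drain took second substrate elsewhere. In ash, cross product took 41.4 % of the charged second substrate, and that share of the charge ending in cross product I called the capture.

Alder, at 65 °C, showed 49.9 % after 2.50 h, a floor, with 0.3 % of starting material left to take, and higher than ash. Its stop came well inside Saturday's hot stage, so I expected Saturday's cross product to be made before the turn, at 49.9 % or more. Cooling could then do no more than re-divide the rest between starting material and target. Taking the ash ratio for that division, though it was read at 38 °C and Saturday's would end at 25 °C, I reckoned Saturday's share at about 18.6 %, which is an estimate and not a bound. Sunday's, with the ash capture, came to 24.4 %, and I expected it to be higher still, being colder than ash.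

The forecast named Sunday's as highest, with Tuesday's 12 %, Sunday's 38 %, Wednesday's 3 % and Saturday's 36 %, on the words “Saturday's spends substrate hot, then re-equilibrates cold, ending near Sunday's”. We agreed on the highest flask but parted on Saturday's, where my figure was lower.

The flasks gave Tuesday's 14.1 %, Sunday's 39.9 %, Wednesday's 4.73 % and Saturday's 6.13 %, so Sunday's stood highest.

    starting material + reagent ⇌ target (K = 190 L mol⁻¹, k = 1300 L mol⁻¹ h⁻¹, Ea = 61.0 kJ mol⁻¹, ΔH = −6.00 kJ mol⁻¹)
    second substrate + reagent → second product (k = 2900 L mol⁻¹ h⁻¹, Ea = 36.0 kJ mol⁻¹)
    starting material + second substrate → cross product (k = 320 L mol⁻¹ h⁻¹, Ea = 68.0 kJ mol⁻¹)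
    gas ⇌ reagent, rate k4*(csat - [reagent]) (kL = 11.0 h⁻¹)
    (constants at 50 °C)

Saturday's gave 6.13 %. Its cross product stood at 78.8 % at the turn, 0.625 d, with second substrate at 0 %, and was still 78.8 % at 3.00 d, while target moved from 3.91 % to 5.15 %. That is a capture of 78.8 %, above my floor. A neighbour of Wednesday's, charged with 0.040 M of starting material, had a capture of 99.3 %, yet that is cross product of 24.8 % of its larger charge, and its share was 35.9 %.

The earlier runs and the new flask are calculated for an exercise; scatter was added.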